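**Retrosynthetic overview**
- The target is reached by late allylic oxidation of an isopropenyl group to the 2‑propenal and acetylation of the C4 hydroxyl (benzofuranone numbering).
- The C3a–C4 bond is made by a SmI2 ketyl‑radical 6‑exo cyclisation of an aldehyde onto a tethered α‑(methoxymethyl)butenolide; loss of methoxide unveils the α‑methylene lactone in the same flask.
- The C7–C7a bond comes from a vinylogous Mukaiyama aldol of a 2‑silyloxyfuran with an α‑quaternary aldehyde; the angelate is installed before ring closure.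
- The vicinal quaternary/tertiary pair (C6/C5) comes from an enantioselective boron‑mediated Ireland–Claisen rearrangement of an (E)‑allylic 3‑methylbut‑3‑enoate made from isoprene monoxide.
- Ring order: the lactone (as butenolide) first, the cyclohexane second.

Assumption: the (R,R)‑bromoborane controller is taken as the enantiomer that gives the (2S,3S) acid of step 2; if its facial sense is opposite, the (S,S)‑controller is used and nothing else changes.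

**Step 1**
Reactants: 1 2‑methyl‑2‑vinyloxirane (racemic); 2 3‑methylbut‑3‑enoic acid
Product: 4 (2E)‑3‑methyl‑4‑[(triethylsilyl)oxy]but‑2‑en‑1‑yl 3‑methylbut‑3‑enoate, via hydroxy ester 3 (not isolated)
Conditions: Pd(PPh3)4 (2 mol%), THF, 0 °C → rt; then imidazole, Et3SiCl, 0 °C; SiO2 (minor Z isomer removed)
Reagents that add atoms: chlorotriethylsilane, CC[Si](Cl)(CC)CC
Why: Tsuji–Trost‑type opening in which zerovalent palladium ionises the vinyl epoxide to a π‑allyl complex, the carboxylate adds at the unsubstituted distal terminus (1,4‑addition) and reversible ionisation of the allylic ester funnels material to the more stable E‑trisubstituted alkene, after which the primary alcohol is silylated in the same flask; no stereocentre is formed (the epoxide centre is destroyed).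

**Step 2**
Reactants: 4 (2E)‑3‑methyl‑4‑[(triethylsilyl)oxy]but‑2‑en‑1‑yl 3‑methylbut‑3‑enoate
Product: 6 (2S,3S)‑3‑methyl‑2‑(prop‑1‑en‑2‑yl)‑3‑{[(triethylsilyl)oxy]methyl}pent‑4‑enoic acid, via boron ketene acetal 5 (not isolated)
Conditions: (4R,5R)‑2‑bromo‑4,5‑diphenyl‑1,3‑bis{[3,5‑bis(trifluoromethyl)phenyl]sulfonyl}‑1,3,2‑diazaborolidine (1.2 equiv), Et3N, toluene–hexane, −78 °C then 4 °C, several days; pH 4 work‑up
Reagents that add atoms: none
Why: Corey's enantioselective boron‑mediated Ireland–Claisen rearrangement, in which soft enolisation with Et3N in a non‑polar medium gives the E(O) boron dienolate and the chair [3,3] shift of the E‑allylic ester (isopropenyl and methyl both pseudo‑axial) sets C2 and the quaternary C3 in the elemane‑type relationship, the sulfonamide controller choosing the enantioface as in the reported geranyl ester case that leads to the elemene skeleton.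

**Step 3**
Reactants: 6 (2S,3S)‑3‑methyl‑2‑(prop‑1‑en‑2‑yl)‑3‑{[(triethylsilyl)oxy]methyl}pent‑4‑enoic acid
Product: 7 (2S,3S)‑3‑methyl‑2‑(prop‑1‑en‑2‑yl)‑3‑{[(triethylsilyl)oxy]methyl}pent‑4‑en‑1‑ol
Conditions: LiAlH4, THF, 0 °C → rt
Reagents that add atoms: none
Why: Hydride reduction of the carboxylic acid to the primary alcohol leaves the silyl ether and the unconjugated alkenes alone and touches no stereocentre.

**Step 4**
Reactants: 7 (2S,3S)‑3‑methyl‑2‑(prop‑1‑en‑2‑yl)‑3‑{[(triethylsilyl)oxy]methyl}pent‑4‑en‑1‑ol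
Product: 8 tert‑butyl{[(2S,3S)‑3‑methyl‑2‑(prop‑1‑en‑2‑yl)‑3‑{[(triethylsilyl)oxy]methyl}pent‑4‑en‑1‑yl]oxy}dimethylsilane
Conditions: t‑BuMe2SiCl, imidazole, DMF, rt
Reagents that add atoms: tert‑butylchlorodimethylsilane, CC(C)(C)[Si](C)(C)Cl
Why: Standard imidazole‑mediated silylation of the primary alcohol; the tert‑butyldimethylsilyl ether is chosen because it survives the next step, in which the triethylsilyl ether does not.

**Step 5**
Reactants: 8 tert‑butyl{[(2S,3S)‑3‑methyl‑2‑(prop‑1‑en‑2‑yl)‑3‑{[(triethylsilyl)oxy]methyl}pent‑4‑en‑1‑yl]oxy}dimethylsilane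
Product: 9 (2S,3S)‑3‑{[(tert‑butyldimethylsilyl)oxy]methyl}‑2‑ethenyl‑2,4‑dimethylpent‑4‑enal
Conditions: (COCl)2, DMSO, CH2Cl2, −78 → −40 °C; Et3N, −78 °C → rt
Reagents that add atoms: none
Why: Under Swern conditions the chlorodimethylsulfonium salt cleaves a primary triethylsilyl ether and oxidises it directly to the aldehyde while a tert‑butyldimethylsilyl ether survives (known selective oxidative desilylation), and the α‑quaternary aldehyde cannot epimerise.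

**Step 6**
Reactants: 10 furan‑3‑ylmethanol
Product: 11 3‑(methoxymethyl)furan
Conditions: NaH, MeI, THF, 0 °C → rt
Reagents that add atoms: iodomethane, CI
Why: Williamson etherification of the primary alkoxide.

**Step 7**
Reactants: 11 3‑(methoxymethyl)furan
Product: 13 3‑(methoxymethyl)‑2‑[(trimethylsilyl)oxy]furan, via furyllithium 12 (not isolated)
Conditions: n‑BuLi, Et2O, 0 °C; Me3SiOOSiMe3, −78 °C → rt; distil
Reagents that add atoms: bis(trimethylsilyl) peroxide, C[Si](C)(C)OO[Si](C)(C)C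
Why: Ether‑directed lithiation at C2 of the 3‑substituted furan followed by electrophilic oxygenation of the furyllithium with the silyl peroxide gives the 2‑silyloxyfuran (the silyl dienol ether of the butenolide) directly.

**Step 8**
Reactants: 9 (2S,3S)‑3‑{[(tert‑butyldimethylsilyl)oxy]methyl}‑2‑ethenyl‑2,4‑dimethylpent‑4‑enal; 13 3‑(methoxymethyl)‑2‑[(trimethylsilyl)oxy]furan
Product: 15 (5R)‑5‑[(1S,2S,3S)‑3‑{[(tert‑butyldimethylsilyl)oxy]methyl}‑1‑hydroxy‑2,4‑dimethyl‑2‑vinylpent‑4‑en‑1‑yl]‑3‑(methoxymethyl)furan‑2(5H)‑one, via silyl ether 14 (not isolated)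
Conditions: Bu4N Ph3SiF2 (TBAT, 10 mol%), THF, −78 °C; then 1 M HCl, THF, 0 °C
Reagents that add atoms: none
Why: Vinylogous Mukaiyama aldol reaction under Lewis‑base (fluoride) activation, in which the furan‑2‑olate attacks through its γ‑carbon in an open antiperiplanar transition state that gives the 5,1'‑anti (erythro) adduct, on the aldehyde face predicted by the Felkin–Anh model (branched C3' anti to the nucleophile, flat vinyl group outside), so setting C5 (R) and C1' (S); silyl transfer to the aldolate blocks retro‑aldol and the trimethylsilyl group is removed on acidic work‑up.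

**Step 9**
Reactants: 15 (5R)‑5‑[(1S,2S,3S)‑3‑{[(tert‑butyldimethylsilyl)oxy]methyl}‑1‑hydroxy‑2,4‑dimethyl‑2‑vinylpent‑4‑en‑1‑yl]‑3‑(methoxymethyl)furan‑2(5H)‑one; 16 (2Z)‑2‑methylbut‑2‑enoic acid (angelic acid)
Product: 18 (1S,2S,3S)‑3‑{[(tert‑butyldimethylsilyl)oxy]methyl}‑1‑[(2R)‑4‑(methoxymethyl)‑5‑oxo‑2,5‑dihydrofuran‑2‑yl]‑2,4‑dimethyl‑2‑vinylpent‑4‑en‑1‑yl (2Z)‑2‑methylbut‑2‑enoate, via mixed anhydride 17 (not isolated)
Conditions: 16, 2,4,6‑Cl3C6H2COCl, Et3N, toluene, rt, filter and concentrate; then 15, toluene, 75 °C (no DMAP, no base)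
Reagents that add atoms: none
Why: Yamaguchi‑type esterification through the mixed anhydride heated without DMAP (Greene's conditions for angelates) acylates the hindered secondary alcohol without Z to E isomerisation to the tiglate and, being base‑free, without epimerising the butenolide γ‑carbon.

**Step 10**
Reactants: 18 (1S,2S,3S)‑3‑{[(tert‑butyldimethylsilyl)oxy]methyl}‑1‑[(2R)‑4‑(methoxymethyl)‑5‑oxo‑2,5‑dihydrofuran‑2‑yl]‑2,4‑dimethyl‑2‑vinylpent‑4‑en‑1‑yl (2Z)‑2‑methylbut‑2‑enoate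
Product: 19 (1S,2S,3S)‑3‑(hydroxymethyl)‑1‑[(2R)‑4‑(methoxymethyl)‑5‑oxo‑2,5‑dihydrofuran‑2‑yl]‑2,4‑dimethyl‑2‑vinylpent‑4‑en‑1‑yl (2Z)‑2‑methylbut‑2‑enoate
Conditions: HF·pyridine, pyridine, THF, 0 °C → rt
Reagents that add atoms: none
Why: Buffered fluoride cleavage of the primary silyl ether under non‑basic conditions leaves both esters and the butenolide intact.

**Step 11**
Reactants: 19 (1S,2S,3S)‑3‑(hydroxymethyl)‑1‑[(2R)‑4‑(methoxymethyl)‑5‑oxo‑2,5‑dihydrofuran‑2‑yl]‑2,4‑dimethyl‑2‑vinylpent‑4‑en‑1‑yl (2Z)‑2‑methylbut‑2‑enoate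
Product: 20 (1S,2S,3S)‑3‑formyl‑1‑[(2R)‑4‑(methoxymethyl)‑5‑oxo‑2,5‑dihydrofuran‑2‑yl]‑2,4‑dimethyl‑2‑vinylpent‑4‑en‑1‑yl (2Z)‑2‑methylbut‑2‑enoate
Conditions: Dess–Martin periodinane, NaHCO3, CH2Cl2, 0 °C; used at once
Reagents that add atoms: none
Why: Dess–Martin oxidation under bicarbonate buffer gives the β,γ‑unsaturated aldehyde without conjugation or epimerisation of its α‑centre.

**Step 12**
Reactants: 20 (1S,2S,3S)‑3‑formyl‑1‑[(2R)‑4‑(methoxymethyl)‑5‑oxo‑2,5‑dihydrofuran‑2‑yl]‑2,4‑dimethyl‑2‑vinylpent‑4‑en‑1‑yl (2Z)‑2‑methylbut‑2‑enoate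
Product: 22 (3aR,4S,5S,6S,7S,7aR)‑4‑(acetyloxy)‑6‑ethenyl‑6‑methyl‑3‑methylidene‑2‑oxo‑5‑(prop‑1‑en‑2‑yl)octahydro‑1‑benzofuran‑7‑yl (2Z)‑2‑methylbut‑2‑enoate, via cyclised alcohol 21 (not isolated)
Conditions: SmI2 (2.5 equiv), HMPA, THF (0.01 M), −78 → 0 °C; then Ac2O, DMAP, 0 °C → rt
Reagents that add atoms: acetic anhydride, CC(=O)OC(C)=O
Why: Proposed new method: divalent samarium reduces the aldehyde to a ketyl radical that adds 6‑exo‑trig to the butenolide β‑carbon from the face of the tether (cis ring fusion, C3a) through a chair‑like transition state with the O–Sm group pseudo‑equatorial (the axial alternative clashes with the axial vinyl group and the lactone oxygen), which sets C4 trans to the lactone carbon; the α‑lactone radical is then reduced to the trivalent samarium enolate, which expels methoxide (E1cB) to unveil the exo‑methylene group, and the C4 alkoxide is acetylated in the flask before it can translactonise; the closest known reactions are SmI2 ketyl–olefin cyclisations onto unsaturated esters and Molander's ketyl–olefin cyclisation/β‑elimination sequences.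

**Step 13**
Reactants: 22 (3aR,4S,5S,6S,7S,7aR)‑4‑(acetyloxy)‑6‑ethenyl‑6‑methyl‑3‑methylidene‑2‑oxo‑5‑(prop‑1‑en‑2‑yl)octahydro‑1‑benzofuran‑7‑yl (2Z)‑2‑methylbut‑2‑enoate
Product: 23 (3aR,4S,5R,6S,7S,7aR)‑4‑(acetyloxy)‑6‑ethenyl‑6‑methyl‑3‑methylidene‑2‑oxo‑5‑(3‑oxoprop‑1‑en‑2‑yl)octahydro‑1‑benzofuran‑7‑yl (2Z)‑2‑methylbut‑2‑enoate
Conditions: SeO2 (2 equiv), 1,4‑dioxane, 80 °C
Reagents that add atoms: selenium dioxide, O=[Se]=O
Why: Riley allylic oxidation (ene reaction then [2,3]‑shift) occurs at the only electron‑rich alkene that has allylic hydrogens, on its methyl group rather than the ring methine, and runs on to the enal, whereas the vinyl group has no allylic hydrogen and the two conjugated alkenes are deactivated.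

**Compound list**
1 | 2‑methyl‑2‑vinyloxirane (racemic) | CC1(C=C)CO1 | starting material
2 | 3‑methylbut‑3‑enoic acid | C=C(C)CC(=O)O | starting material
3 | (2E)‑4‑hydroxy‑3‑methylbut‑2‑en‑1‑yl 3‑methylbut‑3‑enoate | C=C(C)CC(=O)OC/C=C(C)/CO | intermediate
4 | (2E)‑3‑methyl‑4‑[(triethylsilyl)oxy]but‑2‑en‑1‑yl 3‑methylbut‑3‑enoate | C=C(C)CC(=O)OC/C=C(C)/CO[Si](CC)(CC)CC | intermediate
5 | (4R,5R)‑2‑{[3‑methyl‑1‑{[(2E)‑3‑methyl‑4‑[(triethylsilyl)oxy]but‑2‑en‑1‑yl]oxy}buta‑1,3‑dien‑1‑yl]oxy}‑4,5‑diphenyl‑1,3‑bis{[3,5‑bis(trifluoromethyl)phenyl]sulfonyl}‑1,3,2‑diazaborolidine, E(O) ketene acetal (isopropenyl cis to the allyloxy group; 1Z by CIP) | C=C(C)/C=C(/OB1N(S(=O)(=O)c2cc(C(F)(F)F)cc(C(F)(F)F)c2)[C@H](c2ccccc2)[C@@H](c2ccccc2)N1S(=O)(=O)c1cc(C(F)(F)F)cc(C(F)(F)F)c1)OC/C=C(C)/CO[Si](CC)(CC)CC | intermediate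
6 | (2S,3S)‑3‑methyl‑2‑(prop‑1‑en‑2‑yl)‑3‑{[(triethylsilyl)oxy]methyl}pent‑4‑enoic acid | C=C[C@]([C@@H](C(=O)O)C(C)=C)(C)CO[Si](CC)(CC)CC | intermediate
7 | (2S,3S)‑3‑methyl‑2‑(prop‑1‑en‑2‑yl)‑3‑{[(triethylsilyl)oxy]methyl}pent‑4‑en‑1‑ol | C=C[C@]([C@@H](CO)C(C)=C)(C)CO[Si](CC)(CC)CC | intermediate
8 | tert‑butyl{[(2S,3S)‑3‑methyl‑2‑(prop‑1‑en‑2‑yl)‑3‑{[(triethylsilyl)oxy]methyl}pent‑4‑en‑1‑yl]oxy}dimethylsilane | C=C[C@]([C@@H](CO[Si](C)(C)C(C)(C)C)C(C)=C)(C)CO[Si](CC)(CC)CC | intermediate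
9 | (2S,3S)‑3‑{[(tert‑butyldimethylsilyl)oxy]methyl}‑2‑ethenyl‑2,4‑dimethylpent‑4‑enal | C=C[C@]([C@@H](CO[Si](C)(C)C(C)(C)C)C(C)=C)(C)C=O | intermediate
10 | furan‑3‑ylmethanol | OCc1ccoc1 | starting material
11 | 3‑(methoxymethyl)furan | COCc1ccoc1 | intermediate
12 | [3‑(methoxymethyl)furan‑2‑yl]lithium | [Li]c1occc1COC | intermediate
13 | 3‑(methoxymethyl)‑2‑[(trimethylsilyl)oxy]furan | COCc1ccoc1O[Si](C)(C)C | intermediate
14 | (5R)‑5‑[(1S,2S,3S)‑3‑{[(tert‑butyldimethylsilyl)oxy]methyl}‑2,4‑dimethyl‑1‑[(trimethylsilyl)oxy]‑2‑vinylpent‑4‑en‑1‑yl]‑3‑(methoxymethyl)furan‑2(5H)‑one | C=C[C@]([C@@H](CO[Si](C)(C)C(C)(C)C)C(C)=C)(C)[C@H](O[Si](C)(C)C)[C@@H]1OC(=O)C(COC)=C1 | intermediate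
15 | (5R)‑5‑[(1S,2S,3S)‑3‑{[(tert‑butyldimethylsilyl)oxy]methyl}‑1‑hydroxy‑2,4‑dimethyl‑2‑vinylpent‑4‑en‑1‑yl]‑3‑(methoxymethyl)furan‑2(5H)‑one | C=C[C@]([C@@H](CO[Si](C)(C)C(C)(C)C)C(C)=C)(C)[C@H](O)[C@@H]1OC(=O)C(COC)=C1 | intermediate
16 | (2Z)‑2‑methylbut‑2‑enoic acid (angelic acid) | C/C=C(/C)C(=O)O | starting material
17 | (2Z)‑2‑methylbut‑2‑enoic 2,4,6‑trichlorobenzoic anhydride | C/C=C(/C)C(=O)OC(=O)c1c(Cl)cc(Cl)cc1Cl | intermediate
18 | (1S,2S,3S)‑3‑{[(tert‑butyldimethylsilyl)oxy]methyl}‑1‑[(2R)‑4‑(methoxymethyl)‑5‑oxo‑2,5‑dihydrofuran‑2‑yl]‑2,4‑dimethyl‑2‑vinylpent‑4‑en‑1‑yl (2Z)‑2‑methylbut‑2‑enoate | C=C[C@]([C@@H](CO[Si](C)(C)C(C)(C)C)C(C)=C)(C)[C@H](OC(=O)/C(C)=C\C)[C@@H]1OC(=O)C(COC)=C1 | intermediate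
19 | (1S,2S,3S)‑3‑(hydroxymethyl)‑1‑[(2R)‑4‑(methoxymethyl)‑5‑oxo‑2,5‑dihydrofuran‑2‑yl]‑2,4‑dimethyl‑2‑vinylpent‑4‑en‑1‑yl (2Z)‑2‑methylbut‑2‑enoate | C=C[C@]([C@@H](CO)C(C)=C)(C)[C@H](OC(=O)/C(C)=C\C)[C@@H]1OC(=O)C(COC)=C1 | intermediate
20 | (1S,2S,3S)‑3‑formyl‑1‑[(2R)‑4‑(methoxymethyl)‑5‑oxo‑2,5‑dihydrofuran‑2‑yl]‑2,4‑dimethyl‑2‑vinylpent‑4‑en‑1‑yl (2Z)‑2‑methylbut‑2‑enoate | C=C[C@]([C@@H](C=O)C(C)=C)(C)[C@H](OC(=O)/C(C)=C\C)[C@@H]1OC(=O)C(COC)=C1 | intermediate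
21 | (3aR,4S,5S,6S,7S,7aR)‑6‑ethenyl‑4‑hydroxy‑6‑methyl‑3‑methylidene‑2‑oxo‑5‑(prop‑1‑en‑2‑yl)octahydro‑1‑benzofuran‑7‑yl (2Z)‑2‑methylbut‑2‑enoate (present in the flask as its samarium alkoxide) | C=C[C@]1(C)[C@H](OC(=O)/C(C)=C\C)[C@@H]2OC(=O)C(=C)[C@@H]2[C@@H](O)[C@H]1C(C)=C | intermediate
22 | (3aR,4S,5S,6S,7S,7aR)‑4‑(acetyloxy)‑6‑ethenyl‑6‑methyl‑3‑methylidene‑2‑oxo‑5‑(prop‑1‑en‑2‑yl)octahydro‑1‑benzofuran‑7‑yl (2Z)‑2‑methylbut‑2‑enoate | C=C[C@]1(C)[C@H](OC(=O)/C(C)=C\C)[C@@H]2OC(=O)C(=C)[C@@H]2[C@@H](OC(C)=O)[C@H]1C(C)=C | intermediate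
23 | (3aR,4S,5R,6S,7S,7aR)‑4‑(acetyloxy)‑6‑ethenyl‑6‑methyl‑3‑methylidene‑2‑oxo‑5‑(3‑oxoprop‑1‑en‑2‑yl)octahydro‑1‑benzofuran‑7‑yl (2Z)‑2‑methylbut‑2‑enoate | C=C[C@]1(C)[C@H](OC(=O)/C(C)=C\C)[C@@H]2OC(=O)C(=C)[C@@H]2[C@@H](OC(C)=O)[C@H]1C(=C)C=O | target

**Step count**
Total steps: 13. Longest linear sequence: 11 (steps 1–5 and 8–13; steps 6–7 make the furan partner).

**Three steps most likely to fail**

Step 8 (two new stereocentres under weak substrate control; the α‑quaternary centre offers only methyl versus vinyl to direct the face). The fallback moves the aldol to the Lewis‑acid manifold and corrects C5 afterwards. It sets out from 9 and 13: BF3·OEt2 in CH2Cl2 at −78 °C gives, through the usual syn‑selective open transition state and with tighter Felkin control, the 5‑epimeric butenolide (5S)‑5‑[(1S,2S,3S)‑3‑{[(tert‑butyldimethylsilyl)oxy]methyl}‑1‑hydroxy‑2,4‑dimethyl‑2‑vinylpent‑4‑en‑1‑yl]‑3‑(methoxymethyl)furan‑2(5H)‑one F1. Catalytic DBU in CH2Cl2 then equilibrates the acidic butenolide γ‑centre through the 2‑hydroxyfuran tautomer; 15 is separated, F1 is recycled, and the route is rejoined at 15.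

Step 12 (the cascade may stop before methoxide loss, or the C4 alkoxide may translactonise on warming). The fallback separates ring closure from the unveiling of the methylene group. It sets out from 20: SmI2 with t‑BuOH in THF at −78 °C gives the protonated cyclisation product (3aR,4S,5S,6S,7S,7aR)‑6‑ethenyl‑4‑hydroxy‑3‑(methoxymethyl)‑6‑methyl‑2‑oxo‑5‑(prop‑1‑en‑2‑yl)octahydro‑1‑benzofuran‑7‑yl (2Z)‑2‑methylbut‑2‑enoate F2 (C3 epimers). Ac2O and pyridine give its acetate (3aR,4S,5S,6S,7S,7aR)‑4‑(acetyloxy)‑6‑ethenyl‑3‑(methoxymethyl)‑6‑methyl‑2‑oxo‑5‑(prop‑1‑en‑2‑yl)octahydro‑1‑benzofuran‑7‑yl (2Z)‑2‑methylbut‑2‑enoate F3. DBU in CH2Cl2 at rt eliminates methanol (E1cB) and the route is rejoined at 22.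

Step 13 (late oxidation next to three other alkenes; over‑oxidation or attack at the ring methine is possible). The fallback brings the oxygen in by a Schenck ene reaction instead. It sets out from 22: O2, tetraphenylporphyrin and visible light in CH2Cl2 at 0 °C give the primary allylic hydroperoxide (3aR,4S,5S,6S,7S,7aR)‑4‑(acetyloxy)‑6‑ethenyl‑5‑(3‑hydroperoxyprop‑1‑en‑2‑yl)‑6‑methyl‑3‑methylidene‑2‑oxooctahydro‑1‑benzofuran‑7‑yl (2Z)‑2‑methylbut‑2‑enoate F4. The ring methine is not abstracted because allylic strain holds its C–H in the alkene plane. Ac2O and pyridine (Kornblum–DeLaMare dehydration) then give 23.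

**Further compounds**
F1 | step 8 | (5S)‑5‑[(1S,2S,3S)‑3‑{[(tert‑butyldimethylsilyl)oxy]methyl}‑1‑hydroxy‑2,4‑dimethyl‑2‑vinylpent‑4‑en‑1‑yl]‑3‑(methoxymethyl)furan‑2(5H)‑one | C=C[C@]([C@@H](CO[Si](C)(C)C(C)(C)C)C(C)=C)(C)[C@H](O)[C@H]1OC(=O)C(COC)=C1
F2 | step 12 | (3aR,4S,5S,6S,7S,7aR)‑6‑ethenyl‑4‑hydroxy‑3‑(methoxymethyl)‑6‑methyl‑2‑oxo‑5‑(prop‑1‑en‑2‑yl)octahydro‑1‑benzofuran‑7‑yl (2Z)‑2‑methylbut‑2‑enoate (C3 epimers) | C=C[C@]1(C)[C@H](OC(=O)/C(C)=C\C)[C@@H]2OC(=O)C(COC)[C@@H]2[C@@H](O)[C@H]1C(C)=C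
F3 | step 12 | (3aR,4S,5S,6S,7S,7aR)‑4‑(acetyloxy)‑6‑ethenyl‑3‑(methoxymethyl)‑6‑methyl‑2‑oxo‑5‑(prop‑1‑en‑2‑yl)octahydro‑1‑benzofuran‑7‑yl (2Z)‑2‑methylbut‑2‑enoate (C3 epimers) | C=C[C@]1(C)[C@H](OC(=O)/C(C)=C\C)[C@@H]2OC(=O)C(COC)[C@@H]2[C@@H](OC(C)=O)[C@H]1C(C)=C
F4 | step 13 | (3aR,4S,5S,6S,7S,7aR)‑4‑(acetyloxy)‑6‑ethenyl‑5‑(3‑hydroperoxyprop‑1‑en‑2‑yl)‑6‑methyl‑3‑methylidene‑2‑oxooctahydro‑1‑benzofuran‑7‑yl (2Z)‑2‑methylbut‑2‑enoate | C=C[C@]1(C)[C@H](OC(=O)/C(C)=C\C)[C@@H]2OC(=O)C(=C)[C@@H]2[C@@H](OC(C)=O)[C@H]1C(=C)COO
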